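**Plan**

1. Retrosynthesis: the six aryl acetates come off last. The cyclohexene is cut at C(a)–C(b), between the benzylic carbon on C-8 of flavone ring A and the ring alkene carbon, which leaves a benzylic carbinol and a (Z)-vinylsilane. The carbinol is cut at C(a)–C(f) (aldol) into a flavone-8-carbaldehyde and an aryl ketone.
2. The ketone is cut at C(f)–C(=O) (alkyllithium plus aryl aldehyde) and at C(e)–C(d) (auxiliary-controlled enolate alkylation with a (Z)-silylallyl bromide). The flavone is cut at C-8–CHO and across the pyranone (O-1–C-2 and C-2–C-3).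
3. Forward: silylallyl bromide (steps 1–3), ketone (steps 4–13), flavone with its pyranone ring closed in step 20 and formylated in step 22, aldol union in step 23, cyclohexene closed last in step 24, deacetylation in step 25.
4. Stereochemistry: C-e comes from alkylation on (S)-4-benzyloxazolidin-2-one (step 6). The Z alkene comes from anti-carbomagnesiation (step 1) and is carried through SN2 and ipso substitution. C-a is set by the chair-like ring closure relative to C-e, and C-f settles by enol equilibration to the all-trans ketone.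
5. Enabling feature: C-a sits on C-8 of ring A, para to the free 5-OH and ortho to O-7 and O-1, so its carbinol ionises to a quinone-methide-like cation. In the target C-a is bonded to alkene carbon b, so a vinylsilane at b can capture that cation and leave the b=c alkene with the methyl on c.

Key step: step 24

Abbreviations: TBS = tert-butyldimethylsilyl; TIPS = triisopropylsilyl; prenyl = 3-methylbut-2-en-1-yl. Ring atoms: a = CH bearing the flavone, b = alkene CH, c = alkene C bearing CH3, d = CH2, e = CH bearing the 2,4-dioxygenated phenyl ring, f = CH bearing the aroyl group.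

Assumption: the carbinol of step 11 and the aldol adducts of steps 19 and 23 are carried on as epimer mixtures at their new sp3 centres, because each of these centres is oxidised, ionised or equilibrated in the step that follows.

**Route**

Step 1
Reactants: 1 prop-2-yn-1-ol
Product: 3 (Z)-3-iodo-2-methylprop-2-en-1-ol, via cyclic alkenylmagnesium alkoxide 2 (not isolated)
Conditions: MeMgBr (3 equiv), CuI (10 mol%), THF, −10 °C → rt; then I2, −78 → 0 °C
Reagents that add atoms: methylmagnesium bromide C[Mg]Br; iodine II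
Why: Copper-catalysed anti-carbomagnesiation of the propargylic alkoxide puts methyl on C-2 and magnesium on C-3 inside a five-membered chelate, so iodinolysis with retention should give only the Z iodide.

Step 2
Reactants: 3 (Z)-3-iodo-2-methylprop-2-en-1-ol
Product: 6 (Z)-2-methyl-3-(trimethylsilyl)prop-2-en-1-ol, via dilithio alkoxide 4 (not isolated), via C,O-bis(trimethylsilyl) ether 5 (not isolated)
Conditions: t-BuLi (3.1 equiv), Et2O, −78 °C; Me3SiCl (2.5 equiv), −78 °C → rt; then citric acid (cat.), MeOH, rt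
Reagents that add atoms: chlorotrimethylsilane C[Si](C)(C)Cl
Why: Iodine–lithium exchange and C-silylation of the alkenyllithium both retain the alkene geometry, and acidic methanolysis then cleaves only the labile O–Si bond.

Step 3
Reactants: 6 (Z)-2-methyl-3-(trimethylsilyl)prop-2-en-1-ol
Product: 7 (Z)-(3-bromo-2-methylprop-1-en-1-yl)trimethylsilane
Conditions: CBr4, PPh3, CH2Cl2, 0 °C
Reagents that add atoms: carbon tetrabromide BrC(Br)(Br)Br
Why: The Appel reaction converts the primary allylic alcohol into the bromide by SN2 displacement of the oxyphosphonium ion under neutral conditions that leave the vinylsilane and its geometry untouched.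

Step 4
Reactants: 8 (2,4-dihydroxyphenyl)acetic acid
Product: 10 [2,4-bis(TBS-oxy)phenyl]acetic acid, via TBS ester 9 (not isolated)
Conditions: TBSCl (3.3 equiv), imidazole, DMF, rt; then AcOH–THF–H2O (3:1:1), rt
Reagents that add atoms: tert-butyldimethylsilyl chloride CC(C)(C)[Si](C)(C)Cl
Why: Exhaustive O-silylation followed by selective hydrolysis of the far more labile silyl ester is the standard way to silyl-protect the phenols of a hydroxy acid.

Step 5
Reactants: 10 [2,4-bis(TBS-oxy)phenyl]acetic acid; 11 (S)-4-benzyloxazolidin-2-one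
Product: 13 (S)-4-benzyl-3-{[2,4-bis(TBS-oxy)phenyl]acetyl}oxazolidin-2-one, via mixed pivalic anhydride 12 (not isolated)
Conditions: t-BuCOCl, Et3N, THF, −20 °C; then 11, LiCl, −20 °C → rt
Reagents that add atoms: none
Why: N-Acylation of the oxazolidinone through the mixed pivalic anhydride with LiCl activation is the routine entry to acyl oxazolidinones and takes place at the less hindered arylacetyl carbonyl.

Step 6
Reactants: 13 (S)-4-benzyl-3-{[2,4-bis(TBS-oxy)phenyl]acetyl}oxazolidin-2-one; 7 (Z)-(3-bromo-2-methylprop-1-en-1-yl)trimethylsilane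
Product: 15 (S)-4-benzyl-3-{(2S,4Z)-2-[2,4-bis(TBS-oxy)phenyl]-4-methyl-5-(trimethylsilyl)pent-4-enoyl}oxazolidin-2-one, via sodium Z-enolate 14 (not isolated)
Conditions: NaN(SiMe3)2 (1.05 equiv), THF, −78 °C; then 7 (1.5 equiv), −78 → −45 °C
Reagents that add atoms: none
Why: In this Evans alkylation the chelated Z sodium enolate takes the allylic bromide on the face opposite the benzyl group, which sets the new centre as 2S (the later C-e), and the SN2 displacement keeps the Z vinylsilane.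

Step 7
Reactants: 15 the alkylated acyl oxazolidinone
Product: 16 (2S,4Z)-2-[2,4-bis(TBS-oxy)phenyl]-4-methyl-5-(trimethylsilyl)pent-4-en-1-ol
Conditions: LiBH4, MeOH (1.1 equiv), Et2O, 0 °C
Reagents that add atoms: none
Why: Reductive cleavage of the imide with LiBH4 attacks the exocyclic carbonyl and gives the primary alcohol without touching the α-aryl stereocentre, releasing the auxiliary.

Step 8
Reactants: 16 (2S,4Z)-2-[2,4-bis(TBS-oxy)phenyl]-4-methyl-5-(trimethylsilyl)pent-4-en-1-ol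
Product: 17 {(1Z,4S)-4-[2,4-bis(TBS-oxy)phenyl]-5-iodo-2-methylpent-1-en-1-yl}trimethylsilane
Conditions: PPh3, imidazole, I2, CH2Cl2, 0 °C (reagent pre-formed); then 16, 0 °C → rt
Reagents that add atoms: iodine II
Why: Iodination through the oxyphosphonium ion (Appel-type, Garegg–Samuelsson conditions) is an SN2 process remote from the stereocentre, and pre-forming the phosphonium iodide keeps free iodine away from the vinylsilane.

Step 9
Reactants: 18 2,4-dihydroxybenzaldehyde
Product: 19 2,4-dihydroxy-3-prenylbenzaldehyde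
Conditions: 1-bromo-3-methylbut-2-ene (1 equiv), KOH (10% aq.), 0 °C → rt
Reagents that add atoms: 1-bromo-3-methylbut-2-ene CC(C)=CCBr
Why: C-Alkylation of the resorcinolate in water (phenolate C-prenylation) should favour C-3, the carbon flanked by both oxygens, with O-alkylated and C-5 isomers removed by chromatography.

Step 10
Reactants: 19 2,4-dihydroxy-3-prenylbenzaldehyde
Product: 20 2,4-bis(TBS-oxy)-3-prenylbenzaldehyde
Conditions: TBSOTf (2.5 equiv), 2,6-lutidine, CH2Cl2, 0 °C
Reagents that add atoms: tert-butyldimethylsilyl trifluoromethanesulfonate CC(C)(C)[Si](C)(C)OS(=O)(=O)C(F)(F)F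
Why: O-Silylation with the silyl triflate is forceful enough to cap both the free 4-OH and the hindered, hydrogen-bonded 2-OH.

Step 11
Reactants: 17 the primary iodide; 20 2,4-bis(TBS-oxy)-3-prenylbenzaldehyde
Product: 22 (3R,5Z)-1-[2,4-bis(TBS-oxy)-3-prenylphenyl]-3-[2,4-bis(TBS-oxy)phenyl]-5-methyl-6-(trimethylsilyl)hex-5-en-1-ol (both C-1 epimers), via primary alkyllithium 21 (not isolated)
Conditions: 17, t-BuLi (2.1 equiv), Et2O–pentane, −78 °C, 10 min; then 20, −78 °C; AcOH, −78 °C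
Reagents that add atoms: none
Why: Iodine–lithium exchange of the primary iodide at −78 °C should outrun any silyl migration, and 1,2-addition of the alkyllithium to the aldehyde forms the C(f)–C(carbonyl) bond, the carbinol configuration being irrelevant.

Step 12
Reactants: 22 the secondary benzylic alcohol
Product: 23 (3R,5Z)-1-[2,4-bis(TBS-oxy)-3-prenylphenyl]-3-[2,4-bis(TBS-oxy)phenyl]-5-methyl-6-(trimethylsilyl)hex-5-en-1-one
Conditions: Dess–Martin periodinane, NaHCO3, CH2Cl2, 0 °C → rt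
Reagents that add atoms: none
Why: Dess–Martin oxidation gives the aryl ketone under buffered neutral conditions that spare the silyl ethers, both alkenes and the β-stereocentre.

Step 13
Reactants: 23 the tetrasilylated ketone
Product: 25 (3R,5Z)-1-(2,4-diacetoxy-3-prenylphenyl)-3-(2,4-diacetoxyphenyl)-5-methyl-6-(trimethylsilyl)hex-5-en-1-one, via tetraphenol 24 (not isolated)
Conditions: Bu4NF (4.4 equiv), AcOH (4.4 equiv), THF, 0 °C; then Ac2O (8 equiv), Et3N, DMAP (cat.), 0 °C → rt
Reagents that add atoms: acetic anhydride CC(=O)OC(C)=O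
Why: Buffered fluoride desilylation followed by acetylation in the same flask exchanges the four silyl ethers for acetates without acid, so the phenol near the ketone cannot close a chromene and the vinylsilane survives.

Step 14
Reactants: 26 2',4',6'-trihydroxyacetophenone
Product: 27 1-[2-hydroxy-4,6-bis(TIPS-oxy)phenyl]ethanone
Conditions: i-Pr3SiCl (2.1 equiv), imidazole, DMF, 0 °C → rt
Reagents that add atoms: triisopropylsilyl chloride CC(C)[Si](Cl)(C(C)C)C(C)C
Why: O-Silylation of the symmetrical triphenol should stop after two TIPS groups because the remaining hydroxyl is hydrogen-bonded to the acetyl group.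

Step 15
Reactants: 27 1-[2-hydroxy-4,6-bis(TIPS-oxy)phenyl]ethanone
Product: 28 1-[2-hydroxy-3-iodo-4,6-bis(TIPS-oxy)phenyl]ethanone
Conditions: N-iodosuccinimide (1.05 equiv), CH2Cl2, 0 °C, dark
Reagents that add atoms: N-iodosuccinimide O=C1CCC(=O)N1I
Why: Electrophilic aromatic iodination is directed ortho to the free phenol, and C-5 between two bulky TIPS ethers is shielded, so iodine should enter C-3.

Step 16
Reactants: 28 1-[2-hydroxy-3-iodo-4,6-bis(TIPS-oxy)phenyl]ethanone
Product: 30 1-[2-hydroxy-3-iodo-4,6-bis(TIPS-oxy)phenyl]-5-methylhex-4-en-1-one, via dilithium phenoxide-enolate 29 (not isolated)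
Conditions: LiN(SiMe3)2 (2.2 equiv), THF, −78 °C; 1-bromo-3-methylbut-2-ene (1.05 equiv), DMPU, −78 → −50 °C; AcOH
Reagents that add atoms: 1-bromo-3-methylbut-2-ene CC(C)=CCBr
Why: Enolate C-alkylation within the phenoxide–enolate dianion is faster than O-alkylation of the chelated phenoxide, and the low temperature avoids silyl transfer to the enolate.

Step 17
Reactants: 18 2,4-dihydroxybenzaldehyde
Product: 31 2-hydroxy-4-(prenyloxy)benzaldehyde
Conditions: 1-bromo-3-methylbut-2-ene (1.05 equiv), K2CO3 (1.1 equiv), acetone, rt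
Reagents that add atoms: 1-bromo-3-methylbut-2-ene CC(C)=CCBr
Why: Williamson etherification is selective for the 4-OH because the 2-OH is hydrogen-bonded to the aldehyde and far less nucleophilic.

Step 18
Reactants: 31 2-hydroxy-4-(prenyloxy)benzaldehyde
Product: 32 4-(prenyloxy)-2-(TIPS-oxy)benzaldehyde
Conditions: i-Pr3SiCl, imidazole, DMF, rt
Reagents that add atoms: triisopropylsilyl chloride CC(C)[Si](Cl)(C(C)C)C(C)C
Why: O-Silylation of the remaining phenol gives a base-stable ether that blocks this oxygen from taking part in the later pyranone closure.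

Step 19
Reactants: 30 the α-prenyl ketone; 32 4-(prenyloxy)-2-(TIPS-oxy)benzaldehyde
Product: 34 3-hydroxy-1-[2-hydroxy-3-iodo-4,6-bis(TIPS-oxy)phenyl]-2-prenyl-3-[4-(prenyloxy)-2-(TIPS-oxy)phenyl]propan-1-one (diastereomer mixture), via dilithium phenoxide-enolate 33 (not isolated)
Conditions: 30, LiN(SiMe3)2 (2.2 equiv), THF, −78 °C; then 32, −78 °C; AcOH, −78 °C
Reagents that add atoms: none
Why: Aldol addition of the lithium enolate to the non-enolisable aldehyde with a cold quench gives the β-hydroxy ketone, whose two new stereocentres are removed in the next step.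

Step 20
Reactants: 34 the β-hydroxy ketone
Product: 36 8-iodo-3-prenyl-2-[4-(prenyloxy)-2-(TIPS-oxy)phenyl]-5,7-bis(TIPS-oxy)-4H-chromen-4-one, via 1,3-diketone 35 (not isolated)
Conditions: Dess–Martin periodinane, NaHCO3, CH2Cl2, 0 °C → rt; silica pad; then PPTS (0.3 equiv), toluene, 90 °C
Reagents that add atoms: none
Why: Dess–Martin oxidation gives the 1,3-diketone, and mild acid-catalysed cyclodehydration (the flavone-forming step of the Baker–Venkataraman route) closes the pyranone through the only free phenol, the one next to iodine, which fixes iodine at C-8 and spares the silyl and prenyl ethers.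

Step 21
Reactants: 36 the trisilylated 8-iodoflavone
Product: 38 7-acetoxy-2-[2-acetoxy-4-(prenyloxy)phenyl]-5-hydroxy-8-iodo-3-prenyl-4H-chromen-4-one, via triol 37 (not isolated)
Conditions: Bu4NF (3.3 equiv), AcOH (3.3 equiv), THF, 0 °C; then Ac2O (2.3 equiv), pyridine, 0 °C
Reagents that add atoms: acetic anhydride CC(=O)OC(C)=O
Why: Fluoride desilylation followed by controlled acetylation should esterify only the 7- and 2'-OH, since the 5-OH is chelated to the C-4 carbonyl and is the least reactive phenol.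

Step 22
Reactants: 38 the 8-iodoflavone diacetate
Product: 39 7-acetoxy-2-[2-acetoxy-4-(prenyloxy)phenyl]-5-hydroxy-4-oxo-3-prenyl-4H-chromene-8-carbaldehyde
Conditions: CO (1 atm), Bu3SnH (1.1 equiv, slow addition), Pd(PPh3)4 (5 mol%), toluene, 50 °C
Reagents that add atoms: carbon monoxide [C-]#[O+]
Why: Palladium-catalysed reductive carbonylation of the aryl iodide (oxidative addition, CO insertion, hydride transfer from tin) installs the aldehyde at C-8 only and tolerates esters, the free phenol and trisubstituted alkenes.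

Step 23
Reactants: 25 the tetraacetate ketone; 39 the flavone-8-carbaldehyde
Product: 41 7-acetoxy-2-[2-acetoxy-4-(prenyloxy)phenyl]-8-[(3R,5Z)-2-(2,4-diacetoxy-3-prenylbenzoyl)-3-(2,4-diacetoxyphenyl)-1-hydroxy-5-methyl-6-(trimethylsilyl)hex-5-en-1-yl]-5-hydroxy-3-prenyl-4H-chromen-4-one (epimers at side-chain C-1 and C-2), via trimethylsilyl enol ether 40 (not isolated)
Conditions: 25, Me3SiOTf (1.2 equiv), Et3N (1.5 equiv), CH2Cl2, 0 °C; evaporate, pentane, filter; then 39, Sc(OTf)3 (10 mol%), THF–H2O (9:1), 0 °C → rt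
Reagents that add atoms: none
Why: A Mukaiyama aldol addition catalysed by the water-tolerant Lewis acid Sc(OTf)3 forms the C(a)–C(f) bond while tolerating the acetates and the free chelated 5-OH, and the configurations at C-a and C-f are left uncontrolled because step 24 ionises the first and equilibrates the second.

Step 24
Reactants: 41 the aldol adduct carrying the (Z)-vinylsilane
Product: 42 7-acetoxy-2-[2-acetoxy-4-(prenyloxy)phenyl]-8-[(1S,5R,6S)-6-(2,4-diacetoxy-3-prenylbenzoyl)-5-(2,4-diacetoxyphenyl)-3-methylcyclohex-2-en-1-yl]-5-hydroxy-3-prenyl-4H-chromen-4-one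
Conditions: Me3SiOTf (0.3 equiv), CH2Cl2 (0.01 M), −78 → −30 °C; then NaHCO3 (aq.)
Reagents that add atoms: none
Why: The silyl triflate silylates and ionises the benzylic carbinol; the cation at C-a is in effect a protonated para-quinone methide, stabilised by the para 5-OH, the ortho O-7 and O-1 of ring A, and it is also reached from any enone formed by loss of the C-f proton, so all epimers of 41 converge. The (Z)-vinylsilane attacks through its silicon-bearing carbon b to give the tertiary β-silyl cation at C-c, whose pseudoaxial C–Si bond is aligned for loss of Me3Si+, which regenerates the silyl triflate; this is a vinylsilane-terminated cationic cyclisation, an ipso substitution that returns the alkene at b=c. The cyclohexene closes in the 6-endo mode with respect to the vinylsilane, both alkene carbons ending in the ring. The new stereocentre C-a is set by a chair-like transition state in which the aryl group on the fixed centre C-e and the flavonyl group on the cationic carbon are both pseudoequatorial (cis-1,3), and C-f settles trans to both by enol equilibration. The step needs attack at carbon b and not at carbon c or by an oxygen nucleophile: the β-silicon effect and the tertiary cation at c secure the first, and the acetates on the two ortho oxygens that could otherwise close a chroman or a chromanone secure the second, while also keeping the C-prenyl groups from acid-induced chroman formation.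

Step 25
Reactants: 42 the cyclised hexaacetate
Product: 43 5,7-dihydroxy-8-[(1S,5R,6S)-6-(2,4-dihydroxy-3-prenylbenzoyl)-5-(2,4-dihydroxyphenyl)-3-methylcyclohex-2-en-1-yl]-2-[2-hydroxy-4-(prenyloxy)phenyl]-3-prenyl-4H-chromen-4-one (CNP0082413.1)
Conditions: K2CO3 (3 equiv), MeOH (degassed), 0 °C → rt; then pH 5 buffer
Reagents that add atoms: none
Why: Base-mediated methanolysis (transesterification) of the six aryl acetates is fast at rt, leaves the aryl prenyl ether and both C-prenyl groups untouched, and can move C-f only toward the more stable all-trans arrangement.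

**Compound list**

1 | prop-2-yn-1-ol | C#CCO | starting material
2 | 4-methyl-2,5-dihydro-1,2-oxamagnesole (cyclic alkenylmagnesium alkoxide, MgBr2 complex) | CC1=C[Mg]OC1 | intermediate
3 | (Z)-3-iodo-2-methylprop-2-en-1-ol | OC/C(C)=C\I | intermediate
4 | lithium (Z)-3-lithio-2-methylprop-2-en-1-olate | [Li]OC/C(C)=C\[Li] | intermediate
5 | trimethyl{[(Z)-2-methyl-3-(trimethylsilyl)prop-2-en-1-yl]oxy}silane | C[Si](C)(C)OC/C(C)=C\[Si](C)(C)C | intermediate
6 | (Z)-2-methyl-3-(trimethylsilyl)prop-2-en-1-ol | OC/C(C)=C\[Si](C)(C)C | intermediate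
7 | (Z)-(3-bromo-2-methylprop-1-en-1-yl)trimethylsilane | BrC/C(C)=C\[Si](C)(C)C | intermediate
8 | (2,4-dihydroxyphenyl)acetic acid | OC(=O)Cc1ccc(O)cc1O | starting material
9 | tert-butyldimethylsilyl [2,4-bis(TBS-oxy)phenyl]acetate | CC(C)(C)[Si](C)(C)OC(=O)Cc1ccc(O[Si](C)(C)C(C)(C)C)cc1O[Si](C)(C)C(C)(C)C | intermediate
10 | [2,4-bis(TBS-oxy)phenyl]acetic acid | OC(=O)Cc1ccc(O[Si](C)(C)C(C)(C)C)cc1O[Si](C)(C)C(C)(C)C | intermediate
11 | (S)-4-benzyloxazolidin-2-one | O=C1N[C@@H](Cc2ccccc2)CO1 | starting material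
12 | [2,4-bis(TBS-oxy)phenyl]acetic pivalic anhydride | CC(C)(C)C(=O)OC(=O)Cc1ccc(O[Si](C)(C)C(C)(C)C)cc1O[Si](C)(C)C(C)(C)C | intermediate
13 | (S)-4-benzyl-3-{[2,4-bis(TBS-oxy)phenyl]acetyl}oxazolidin-2-one | O=C1OC[C@H](Cc2ccccc2)N1C(=O)Cc1ccc(O[Si](C)(C)C(C)(C)C)cc1O[Si](C)(C)C(C)(C)C | intermediate
14 | sodium (Z)-enolate of 13 | [Na]O/C(N1C(=O)OC[C@@H]1Cc1ccccc1)=C\c1ccc(O[Si](C)(C)C(C)(C)C)cc1O[Si](C)(C)C(C)(C)C | intermediate
15 | (S)-4-benzyl-3-{(2S,4Z)-2-[2,4-bis(TBS-oxy)phenyl]-4-methyl-5-(trimethylsilyl)pent-4-enoyl}oxazolidin-2-one | O=C1OC[C@H](Cc2ccccc2)N1C(=O)[C@H](c1ccc(O[Si](C)(C)C(C)(C)C)cc1O[Si](C)(C)C(C)(C)C)C/C(C)=C\[Si](C)(C)C | intermediate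
16 | (2S,4Z)-2-[2,4-bis(TBS-oxy)phenyl]-4-methyl-5-(trimethylsilyl)pent-4-en-1-ol | OC[C@H](c1ccc(O[Si](C)(C)C(C)(C)C)cc1O[Si](C)(C)C(C)(C)C)C/C(C)=C\[Si](C)(C)C | intermediate
17 | {(1Z,4S)-4-[2,4-bis(TBS-oxy)phenyl]-5-iodo-2-methylpent-1-en-1-yl}trimethylsilane | IC[C@H](c1ccc(O[Si](C)(C)C(C)(C)C)cc1O[Si](C)(C)C(C)(C)C)C/C(C)=C\[Si](C)(C)C | intermediate
18 | 2,4-dihydroxybenzaldehyde | O=Cc1ccc(O)cc1O | starting material
19 | 2,4-dihydroxy-3-prenylbenzaldehyde | O=Cc1ccc(O)c(CC=C(C)C)c1O | intermediate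
20 | 2,4-bis(TBS-oxy)-3-prenylbenzaldehyde | O=Cc1ccc(O[Si](C)(C)C(C)(C)C)c(CC=C(C)C)c1O[Si](C)(C)C(C)(C)C | intermediate
21 | primary alkyllithium from 17 (Li in place of I, same configuration in space) | [Li]C[C@H](c1ccc(O[Si](C)(C)C(C)(C)C)cc1O[Si](C)(C)C(C)(C)C)C/C(C)=C\[Si](C)(C)C | intermediate
22 | (3R,5Z)-1-[2,4-bis(TBS-oxy)-3-prenylphenyl]-3-[2,4-bis(TBS-oxy)phenyl]-5-methyl-6-(trimethylsilyl)hex-5-en-1-ol, both C-1 epimers | OC(C[C@H](c1ccc(O[Si](C)(C)C(C)(C)C)cc1O[Si](C)(C)C(C)(C)C)C/C(C)=C\[Si](C)(C)C)c1ccc(O[Si](C)(C)C(C)(C)C)c(CC=C(C)C)c1O[Si](C)(C)C(C)(C)C | intermediate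
23 | (3R,5Z)-1-[2,4-bis(TBS-oxy)-3-prenylphenyl]-3-[2,4-bis(TBS-oxy)phenyl]-5-methyl-6-(trimethylsilyl)hex-5-en-1-one | O=C(C[C@H](c1ccc(O[Si](C)(C)C(C)(C)C)cc1O[Si](C)(C)C(C)(C)C)C/C(C)=C\[Si](C)(C)C)c1ccc(O[Si](C)(C)C(C)(C)C)c(CC=C(C)C)c1O[Si](C)(C)C(C)(C)C | intermediate
24 | (3R,5Z)-1-(2,4-dihydroxy-3-prenylphenyl)-3-(2,4-dihydroxyphenyl)-5-methyl-6-(trimethylsilyl)hex-5-en-1-one | O=C(C[C@H](c1ccc(O)cc1O)C/C(C)=C\[Si](C)(C)C)c1ccc(O)c(CC=C(C)C)c1O | intermediate
25 | (3R,5Z)-1-(2,4-diacetoxy-3-prenylphenyl)-3-(2,4-diacetoxyphenyl)-5-methyl-6-(trimethylsilyl)hex-5-en-1-one | O=C(C[C@H](c1ccc(OC(C)=O)cc1OC(C)=O)C/C(C)=C\[Si](C)(C)C)c1ccc(OC(C)=O)c(CC=C(C)C)c1OC(C)=O | intermediate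
26 | 2',4',6'-trihydroxyacetophenone | CC(=O)c1c(O)cc(O)cc1O | starting material
27 | 1-[2-hydroxy-4,6-bis(TIPS-oxy)phenyl]ethanone | CC(=O)c1c(O)cc(O[Si](C(C)C)(C(C)C)C(C)C)cc1O[Si](C(C)C)(C(C)C)C(C)C | intermediate
28 | 1-[2-hydroxy-3-iodo-4,6-bis(TIPS-oxy)phenyl]ethanone | CC(=O)c1c(O)c(I)c(O[Si](C(C)C)(C(C)C)C(C)C)cc1O[Si](C(C)C)(C(C)C)C(C)C | intermediate
29 | dilithium phenoxide–enolate of 28 | [Li]OC(=C)c1c(O[Li])c(I)c(O[Si](C(C)C)(C(C)C)C(C)C)cc1O[Si](C(C)C)(C(C)C)C(C)C | intermediate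
30 | 1-[2-hydroxy-3-iodo-4,6-bis(TIPS-oxy)phenyl]-5-methylhex-4-en-1-one | CC(C)=CCCC(=O)c1c(O)c(I)c(O[Si](C(C)C)(C(C)C)C(C)C)cc1O[Si](C(C)C)(C(C)C)C(C)C | intermediate
31 | 2-hydroxy-4-(prenyloxy)benzaldehyde | O=Cc1ccc(OCC=C(C)C)cc1O | intermediate
32 | 4-(prenyloxy)-2-(TIPS-oxy)benzaldehyde | O=Cc1ccc(OCC=C(C)C)cc1O[Si](C(C)C)(C(C)C)C(C)C | intermediate
33 | dilithium phenoxide–enolate of 30 | [Li]OC(=CCC=C(C)C)c1c(O[Li])c(I)c(O[Si](C(C)C)(C(C)C)C(C)C)cc1O[Si](C(C)C)(C(C)C)C(C)C | intermediate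
34 | 3-hydroxy-1-[2-hydroxy-3-iodo-4,6-bis(TIPS-oxy)phenyl]-2-prenyl-3-[4-(prenyloxy)-2-(TIPS-oxy)phenyl]propan-1-one, diastereomer mixture | OC(c1ccc(OCC=C(C)C)cc1O[Si](C(C)C)(C(C)C)C(C)C)C(CC=C(C)C)C(=O)c1c(O)c(I)c(O[Si](C(C)C)(C(C)C)C(C)C)cc1O[Si](C(C)C)(C(C)C)C(C)C | intermediate
35 | 1-[2-hydroxy-3-iodo-4,6-bis(TIPS-oxy)phenyl]-2-prenyl-3-[4-(prenyloxy)-2-(TIPS-oxy)phenyl]propane-1,3-dione | O=C(c1ccc(OCC=C(C)C)cc1O[Si](C(C)C)(C(C)C)C(C)C)C(CC=C(C)C)C(=O)c1c(O)c(I)c(O[Si](C(C)C)(C(C)C)C(C)C)cc1O[Si](C(C)C)(C(C)C)C(C)C | intermediate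
36 | 8-iodo-3-prenyl-2-[4-(prenyloxy)-2-(TIPS-oxy)phenyl]-5,7-bis(TIPS-oxy)-4H-chromen-4-one | CC(C)=CCOc1ccc(-c2oc3c(I)c(O[Si](C(C)C)(C(C)C)C(C)C)cc(O[Si](C(C)C)(C(C)C)C(C)C)c3c(=O)c2CC=C(C)C)c(O[Si](C(C)C)(C(C)C)C(C)C)c1 | intermediate
37 | 5,7-dihydroxy-2-[2-hydroxy-4-(prenyloxy)phenyl]-8-iodo-3-prenyl-4H-chromen-4-one | CC(C)=CCOc1ccc(-c2oc3c(I)c(O)cc(O)c3c(=O)c2CC=C(C)C)c(O)c1 | intermediate
38 | 7-acetoxy-2-[2-acetoxy-4-(prenyloxy)phenyl]-5-hydroxy-8-iodo-3-prenyl-4H-chromen-4-one | CC(C)=CCOc1ccc(-c2oc3c(I)c(OC(C)=O)cc(O)c3c(=O)c2CC=C(C)C)c(OC(C)=O)c1 | intermediate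
39 | 7-acetoxy-2-[2-acetoxy-4-(prenyloxy)phenyl]-5-hydroxy-4-oxo-3-prenyl-4H-chromene-8-carbaldehyde | CC(C)=CCOc1ccc(-c2oc3c(C=O)c(OC(C)=O)cc(O)c3c(=O)c2CC=C(C)C)c(OC(C)=O)c1 | intermediate
40 | trimethylsilyl enol ether of 25 (enol geometry not assigned) | C[Si](C)(C)OC(=C[C@H](c1ccc(OC(C)=O)cc1OC(C)=O)C/C(C)=C\[Si](C)(C)C)c1ccc(OC(C)=O)c(CC=C(C)C)c1OC(C)=O | intermediate
41 | aldol adduct: 7-acetoxy-2-[2-acetoxy-4-(prenyloxy)phenyl]-8-[(3R,5Z)-2-(2,4-diacetoxy-3-prenylbenzoyl)-3-(2,4-diacetoxyphenyl)-1-hydroxy-5-methyl-6-(trimethylsilyl)hex-5-en-1-yl]-5-hydroxy-3-prenyl-4H-chromen-4-one, epimers at side-chain C-1 (a) and C-2 (f) | CC(C)=CCOc1ccc(-c2oc3c(C(O)C(C(=O)c4ccc(OC(C)=O)c(CC=C(C)C)c4OC(C)=O)[C@H](c4ccc(OC(C)=O)cc4OC(C)=O)C/C(C)=C\[Si](C)(C)C)c(OC(C)=O)cc(O)c3c(=O)c2CC=C(C)C)c(OC(C)=O)c1 | intermediate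
42 | 7-acetoxy-2-[2-acetoxy-4-(prenyloxy)phenyl]-8-[(1S,5R,6S)-6-(2,4-diacetoxy-3-prenylbenzoyl)-5-(2,4-diacetoxyphenyl)-3-methylcyclohex-2-en-1-yl]-5-hydroxy-3-prenyl-4H-chromen-4-one | CC(C)=CCOc1ccc(-c2oc3c([C@H]4C=C(C)C[C@@H](c5ccc(OC(C)=O)cc5OC(C)=O)[C@@H]4C(=O)c4ccc(OC(C)=O)c(CC=C(C)C)c4OC(C)=O)c(OC(C)=O)cc(O)c3c(=O)c2CC=C(C)C)c(OC(C)=O)c1 | intermediate
43 | CNP0082413.1: 5,7-dihydroxy-8-[(1S,5R,6S)-6-(2,4-dihydroxy-3-prenylbenzoyl)-5-(2,4-dihydroxyphenyl)-3-methylcyclohex-2-en-1-yl]-2-[2-hydroxy-4-(prenyloxy)phenyl]-3-prenyl-4H-chromen-4-one | CC(C)=CCOc1ccc(-c2oc3c([C@H]4C=C(C)C[C@@H](c5ccc(O)cc5O)[C@@H]4C(=O)c4ccc(O)c(CC=C(C)C)c4O)c(O)cc(O)c3c(=O)c2CC=C(C)C)c(O)c1 | target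

**Step count and risks**

Total step count: 25. Longest linear sequence: 12 steps (steps 1–3, 6–8, 11–13, 23–25).

Steps most likely to fail:

Step 24. After ionisation the cation may simply lose the C-f proton and rest as the enone without ring closure, the vinylsilane may be protodesilylated by triflic acid before it attacks, or the aryl prenyl ether may ionise. The fallback sets out from 41: dehydration with catalytic PPTS over 4 Å molecular sieves in benzene at 60 °C should give the enone F1. Me2AlCl (3 equiv) in CH2Cl2 at −78 → 0 °C should then add the vinylsilane to the aluminium-bound enone in a Lewis-acid-promoted, enone-initiated vinylsilane cyclisation that needs neither a free benzylic cation nor a protic acid. Protonation of the aluminium enolate on work-up brings the route back at 42.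

Step 23. Hydrolysis of the enol silane may outrun its addition to the electron-rich, ortho-substituted aldehyde, and the adduct may revert (retro-aldol) or dehydrate on the Lewis acid. The fallback is a boron-mediated aldol through a closed transition state. From 39, Et3SiOTf and 2,6-lutidine cap the 5-OH as the triethylsilyl ether F2. From 25, Bu2BOTf and i-Pr2NEt in CH2Cl2 at −78 °C give the dibutylboron enolate F3, which should add to F2 and give, after non-oxidative work-up (MeOH, pH 7 buffer), the 5-O-silylated aldol F4. Citric acid in MeOH removes the triethylsilyl group and returns the route at 41.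

Step 22. The aryl–palladium intermediate at the hindered C-8 may take up hydride before CO inserts (hydrodeiodination), and palladium hydride may cleave the aryl prenyl ether. The fallback sets out from 38 and uses no hydride: Stille coupling with Bu3SnCH2OH (Pd(PPh3)4, dioxane, 80 °C) should give the 8-hydroxymethyl flavone F5, and MnO2 in CH2Cl2 oxidises this benzylic alcohol to the aldehyde, returning the route at 39.

Further compounds

F1 | step 24 | 7-acetoxy-2-[2-acetoxy-4-(prenyloxy)phenyl]-8-[(3S,5Z)-2-(2,4-diacetoxy-3-prenylbenzoyl)-3-(2,4-diacetoxyphenyl)-5-methyl-6-(trimethylsilyl)hexa-1,5-dien-1-yl]-5-hydroxy-3-prenyl-4H-chromen-4-one (enone; C-3 unchanged in space, descriptor changes by the sequence rule; C-1=C-2 geometry open) | CC(C)=CCOc1ccc(-c2oc3c(C=C(C(=O)c4ccc(OC(C)=O)c(CC=C(C)C)c4OC(C)=O)[C@H](c4ccc(OC(C)=O)cc4OC(C)=O)C/C(C)=C\[Si](C)(C)C)c(OC(C)=O)cc(O)c3c(=O)c2CC=C(C)C)c(OC(C)=O)c1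
F2 | step 23 | 7-acetoxy-2-[2-acetoxy-4-(prenyloxy)phenyl]-4-oxo-3-prenyl-5-(triethylsilyloxy)-4H-chromene-8-carbaldehyde | CC(C)=CCOc1ccc(-c2oc3c(C=O)c(OC(C)=O)cc(O[Si](CC)(CC)CC)c3c(=O)c2CC=C(C)C)c(OC(C)=O)c1
F3 | step 23 | dibutylboron enolate of 25 | CCCCB(CCCC)OC(=C[C@H](c1ccc(OC(C)=O)cc1OC(C)=O)C/C(C)=C\[Si](C)(C)C)c1ccc(OC(C)=O)c(CC=C(C)C)c1OC(C)=O
F4 | step 23 | 5-O-triethylsilyl ether of 41 (epimers at side-chain C-1 and C-2) | CC(C)=CCOc1ccc(-c2oc3c(C(O)C(C(=O)c4ccc(OC(C)=O)c(CC=C(C)C)c4OC(C)=O)[C@H](c4ccc(OC(C)=O)cc4OC(C)=O)C/C(C)=C\[Si](C)(C)C)c(OC(C)=O)cc(O[Si](CC)(CC)CC)c3c(=O)c2CC=C(C)C)c(OC(C)=O)c1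
F5 | step 22 | 7-acetoxy-2-[2-acetoxy-4-(prenyloxy)phenyl]-5-hydroxy-8-(hydroxymethyl)-3-prenyl-4H-chromen-4-one | CC(C)=CCOc1ccc(-c2oc3c(CO)c(OC(C)=O)cc(O)c3c(=O)c2CC=C(C)C)c(OC(C)=O)c1
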